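**Retrosynthetic overview**

- The last step is one hydrogenation that saturates a butenolide C=C and removes a benzyl ester. Before it, CH2NO2 is oxidised to CO2H, and the malate ester is made from the ω-alcohol and (R)-malic acid through its O-trifluoroacetyl anhydride, which opens at C1.
- Key C–C bond: the bond between the lactone quaternary carbon and the carboxyl-bearing CH (the 2,3-bond of the alkylated succinate). It is made by a catalytic asymmetric vinylogous Michael addition of a γ-(benzyloxycarbonyl)butenolide dienolate to (E)-12-nitrododec-11-en-1-ol. The nitroalkene serves as an α-carboxyl cation (enolonium) equivalent, and both stereocentres are set in this step.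
- The nitroalkene comes from 11-bromoundecan-1-ol (Ganem oxidation, then Henry reaction and dehydration). The butenolide comes from (S)-5-oxotetrahydrofuran-2-carboxylic acid (benzylation, then selenoxide dehydrogenation).
- Rings: the only ring, the γ-lactone, is bought in with the lactone acid and is never opened. It is dehydrogenated to the butenolide to acidify the γ-C–H and re-saturated in the last step.

Assumption: the target is read as drawn ((R)-malate, (S) at the carboxyl-bearing CH, (R) at the lactone quaternary carbon). The facial sense of the aminothiourea toward the nitroalkene is not assigned in advance; the first run shows which antipode is needed.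

**Route**

Step 1
Reactants: 1 11-bromoundecan-1-ol
Product: 2 11-hydroxyundecanal
Conditions: Me3NO (anhydrous, 4 equiv), DMSO, rt, 3 h
Reagents that add atoms: trimethylamine N-oxide, C[N+](C)(C)[O-] (supplies the aldehyde oxygen)
Why: Ganem oxidation: SN2 O-alkylation of the N-oxide by the primary bromide followed by base-induced N–O cleavage turns CH2Br into CHO without touching the free primary alcohol; no stereocentre is involved.

Step 2
Reactants: 2 11-hydroxyundecanal; 3 nitromethane
Product: 7 (E)-12-nitrododec-11-en-1-ol, via nitro diol 4 (not isolated), via bis(trifluoroacetate) 5 (not isolated), via nitroalkene trifluoroacetate 6 (not isolated)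
Conditions: MeNO2 (5 equiv), KOtBu (10 mol%), THF/tBuOH, 0 °C to rt; AcOH quench, evaporate; TFAA (2.2 equiv), Et3N (3.3 equiv), CH2Cl2, −20 to 0 °C; then THF/sat. aq NaHCO3, 0 °C to rt
Reagents that add atoms: none
Why: Henry reaction then dehydration: the β-nitro trifluoroacetate undergoes E1cB elimination to the thermodynamically favoured (E)-nitroalkene, and the primary alcohol, trifluoroacetylated in passing, is freed again because this very labile ester hydrolyses in the bicarbonate work-up.

Step 3
Reactants: 8 (S)-5-oxotetrahydrofuran-2-carboxylic acid; 9 benzyl bromide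
Product: 10 benzyl (2S)-5-oxooxolane-2-carboxylate
Conditions: BnBr (1.1 equiv), K2CO3 (1.2 equiv), DMF, rt
Reagents that add atoms: none
Why: SN2 O-alkylation of the carboxylate gives the benzyl ester, chosen so that the last hydrogenation removes it; the stereocentre is not touched.

Step 4
Reactants: 10 benzyl (2S)-5-oxooxolane-2-carboxylate
Product: 13 benzyl (2S)-5-oxo-2,5-dihydrofuran-2-carboxylate, via selenide 11 (not isolated), via selenoxide 12 (not isolated)
Conditions: LiN(SiMe3)2 (1.05 equiv), THF, −78 °C; PhSeBr (1.1 equiv), −78 °C; then 30% H2O2, pyridine, CH2Cl2, 0 °C to rt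
Reagents that add atoms: none
Why: α-Selenenylation of the kinetic lactone enolate (the unhindered CH2 next to the ring carbonyl) and selenoxide syn-elimination give the butenolide; any C2-selenenylated material would eliminate to the enol-lactone tautomer, which gives the same dienolate in step 5, and the C2 configuration does not matter because it is erased there.

Step 5
Reactants: 7 (E)-12-nitrododec-11-en-1-ol; 13 benzyl (2S)-5-oxo-2,5-dihydrofuran-2-carboxylate
Product: 14 benzyl (2R)-2-[(2R)-12-hydroxy-1-nitrododecan-2-yl]-5-oxo-2,5-dihydrofuran-2-carboxylate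
Conditions: 13 (1.3 equiv), 1-[3,5-bis(trifluoromethyl)phenyl]-3-[trans-2-(dimethylamino)cyclohexyl]thiourea (10 mol%, whichever enantiomer leads to 14), toluene, −20 °C, 48 h
Reagents that add atoms: none
Why: Proposed new method: the tertiary amine of the bifunctional catalyst deprotonates the doubly activated γ-C–H of 13 (α to the ester, vinylogous to the lactone carbonyl) to an ammonium 2-oxidofuran dienolate while the thiourea binds the nitro group of 7, which acts as an α-carboxyl cation (enolonium) equivalent, so that two carbons that both end up α to carboxyl groups are joined; bond formation between the Re face of the γ-carbon and the Re face of Cβ of the (E)-nitroalkene (like topicity, synclinal arrangement with the nitrovinyl unit over the dienolate ring and the alkyl chain anti to the ring oxygen) sets the (R)-quaternary and the (R)-tertiary centre in one step, and the free primary alcohol is a spectator; the closest known reaction types are the aminothiourea-catalysed direct vinylogous Michael addition of γ-substituted butenolides to nitroalkenes and the Mukaiyama–Michael additions of 5-alkoxycarbonyl-2-silyloxyfurans; the pairing of a γ-ester butenolide with an aliphatic nitroalkene and its diastereoselectivity are untested.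

Step 6
Reactants: 14 benzyl (2R)-2-[(2R)-12-hydroxy-1-nitrododecan-2-yl]-5-oxo-2,5-dihydrofuran-2-carboxylate; 15 (R)-malic acid
Product: 18 (3R)-4-({(11R)-11-[(2R)-2-(benzyloxycarbonyl)-5-oxo-2,5-dihydrofuran-2-yl]-12-nitrododecyl}oxy)-3-hydroxy-4-oxobutanoic acid, via trifluoroacetoxysuccinic anhydride 16 (not isolated), via trifluoroacetate 17 (not isolated)
Conditions: 15 (3 equiv), TFAA (neat), 0 °C to rt, evaporate (toluene chase); 14, THF, 0 °C to rt, 12 h; then THF/H2O, rt, 2 h
Reagents that add atoms: none
Why: Regioselective anhydride alcoholysis: TFAA turns malic acid into its O-trifluoroacetyl cyclic anhydride, which the primary alcohol opens at the more electrophilic carbonyl next to the trifluoroacetoxy-bearing carbon to give the 1-ester with the 4-acid free; mild hydrolysis removes the trifluoroacetyl group and the (R)-malate centre is never touched.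

Step 7
Reactants: 18 (3R)-4-({(11R)-11-[(2R)-2-(benzyloxycarbonyl)-5-oxo-2,5-dihydrofuran-2-yl]-12-nitrododecyl}oxy)-3-hydroxy-4-oxobutanoic acid
Product: 19 (2S)-2-[(2R)-2-(benzyloxycarbonyl)-5-oxo-2,5-dihydrofuran-2-yl]-12-{[(2R)-3-carboxy-2-hydroxypropanoyl]oxy}dodecanoic acid
Conditions: NaNO2 (3 equiv), AcOH (10 equiv), DMSO, 35 °C, 12 h
Reagents that add atoms: sodium nitrite, [Na+].[O-]N=O (supplies the oxygen atoms of the new carboxyl group)
Why: Nitrite-mediated Nef-type oxidation of the primary nitroalkane (nitrosation at the nitro-bearing carbon, loss of the original nitro group, hydrolysis) gives the carboxylic acid under weakly acidic conditions that leave the esters, the butenolide and the adjacent C–H stereocentre intact; the label of that centre changes from R to S only because the CIP priorities change.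

Step 8
Reactants: 19 (2S)-2-[(2R)-2-(benzyloxycarbonyl)-5-oxo-2,5-dihydrofuran-2-yl]-12-{[(2R)-3-carboxy-2-hydroxypropanoyl]oxy}dodecanoic acid
Product: 20 (2R)-2-[(1S)-1-carboxy-11-{[(2R)-3-carboxy-2-hydroxypropanoyl]oxy}undecyl]-5-oxooxolane-2-carboxylic acid
Conditions: H2 (1 atm), Pd/C (palladium metal on carbon, 10 wt%), EtOAc, rt
Reagents that add atoms: none
Why: Heterogeneous hydrogenation saturates the butenolide C=C and hydrogenolyses the benzyl ester in one operation; no stereocentre is made or touched, and the quaternary γ-carbon blocks double-bond migration.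

**Compound list**

1 | 11-bromoundecan-1-ol | OCCCCCCCCCCCBr | starting material
2 | 11-hydroxyundecanal | OCCCCCCCCCCC=O | intermediate
3 | nitromethane | C[N+](=O)[O-] | starting material
4 | 1-nitrododecane-2,12-diol (racemic) | OCCCCCCCCCCC(O)C[N+](=O)[O-] | intermediate
5 | 1-nitrododecane-2,12-diyl bis(trifluoroacetate) (racemic) | O=C(OCCCCCCCCCCC(OC(=O)C(F)(F)F)C[N+](=O)[O-])C(F)(F)F | intermediate
6 | (E)-12-nitrododec-11-en-1-yl trifluoroacetate | O=C(OCCCCCCCCCC/C=C/[N+](=O)[O-])C(F)(F)F | intermediate
7 | (E)-12-nitrododec-11-en-1-ol | OCCCCCCCCCC/C=C/[N+](=O)[O-] | intermediate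
8 | (S)-5-oxotetrahydrofuran-2-carboxylic acid | OC(=O)[C@@H]1CCC(=O)O1 | starting material
9 | benzyl bromide | BrCc1ccccc1 | starting material
10 | benzyl (2S)-5-oxooxolane-2-carboxylate | O=C(OCc1ccccc1)[C@@H]1CCC(=O)O1 | intermediate
11 | benzyl (2S)-5-oxo-4-(phenylselanyl)oxolane-2-carboxylate (C4 epimers) | O=C(OCc1ccccc1)[C@@H]1CC([Se]c2ccccc2)C(=O)O1 | intermediate
12 | benzyl (2S)-5-oxo-4-(phenylseleninyl)oxolane-2-carboxylate (C4 epimers) | O=C(OCc1ccccc1)[C@@H]1CC([Se](=O)c2ccccc2)C(=O)O1 | intermediate
13 | benzyl (2S)-5-oxo-2,5-dihydrofuran-2-carboxylate (configuration of no consequence) | O=C(OCc1ccccc1)[C@@H]1C=CC(=O)O1 | intermediate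
14 | benzyl (2R)-2-[(2R)-12-hydroxy-1-nitrododecan-2-yl]-5-oxo-2,5-dihydrofuran-2-carboxylate | OCCCCCCCCCC[C@H](C[N+](=O)[O-])[C@@]1(C(=O)OCc2ccccc2)C=CC(=O)O1 | intermediate
15 | (R)-malic acid | O=C(O)C[C@@H](O)C(=O)O | starting material
16 | (3R)-2,5-dioxooxolan-3-yl trifluoroacetate | O=C1C[C@@H](OC(=O)C(F)(F)F)C(=O)O1 | intermediate
17 | (3R)-4-({(11R)-11-[(2R)-2-(benzyloxycarbonyl)-5-oxo-2,5-dihydrofuran-2-yl]-12-nitrododecyl}oxy)-4-oxo-3-(trifluoroacetoxy)butanoic acid | O=C(O)C[C@@H](OC(=O)C(F)(F)F)C(=O)OCCCCCCCCCC[C@H](C[N+](=O)[O-])[C@@]1(C(=O)OCc2ccccc2)C=CC(=O)O1 | intermediate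
18 | (3R)-4-({(11R)-11-[(2R)-2-(benzyloxycarbonyl)-5-oxo-2,5-dihydrofuran-2-yl]-12-nitrododecyl}oxy)-3-hydroxy-4-oxobutanoic acid | O=C(O)C[C@@H](O)C(=O)OCCCCCCCCCC[C@H](C[N+](=O)[O-])[C@@]1(C(=O)OCc2ccccc2)C=CC(=O)O1 | intermediate
19 | (2S)-2-[(2R)-2-(benzyloxycarbonyl)-5-oxo-2,5-dihydrofuran-2-yl]-12-{[(2R)-3-carboxy-2-hydroxypropanoyl]oxy}dodecanoic acid | O=C(O)C[C@@H](O)C(=O)OCCCCCCCCCC[C@H](C(=O)O)[C@@]1(C(=O)OCc2ccccc2)C=CC(=O)O1 | intermediate
20 | (2R)-2-[(1S)-1-carboxy-11-{[(2R)-3-carboxy-2-hydroxypropanoyl]oxy}undecyl]-5-oxooxolane-2-carboxylic acid | O=C(O)C[C@@H](O)C(=O)OCCCCCCCCCC[C@H](C(=O)O)[C@@]1(C(=O)O)CCC(=O)O1 | target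

**Step count and risks**

Total step count: 8. Longest linear sequence: 6 steps (1, 2, 5, 6, 7, 8; the lactone branch 3, 4, 5, 6, 7, 8 is equally long).

Most likely to fail, first: step 5. The diastereoselectivity of the new quaternary/tertiary pair, and γ- versus α-attack of the dienolate, are not secured by precedent for this substrate pair. The fallback sets out from 13 and comes back at 14. Compound 13 is silylated (iPr3SiOTf, Et3N, CH2Cl2, 0 °C) to benzyl 5-[(triisopropylsilyl)oxy]furan-2-carboxylate F1. F1 is added to 7 in a Mukaiyama–Michael reaction through an open transition state under a chiral Lewis acid, Zn(OTf)2 with 2,2'-isopropylidenebis(4-phenyl-2-oxazoline) of the appropriate hand, in toluene at −20 °C. Aqueous acidic work-up removes the silyl group and gives 14. The open, antiperiplanar geometry has a different simple diastereoselection from the ion-paired pathway, and the ligand enantiomer selects the absolute sense.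

Second: step 2. The free hydroxyl has to survive the dehydration, and the terminal nitroalkene can oligomerise or deconjugate under base. The fallback sets out from 2 and comes back at 7. Compound 2 is methylenated (Ph3PCH3Br, KOtBu, 2.2 equiv, THF, 0 °C) to dodec-11-en-1-ol F2. The terminal alkene is then nitrated directly to the (E)-nitroalkene with AgNO2 and TEMPO (2,2,6,6-tetramethylpiperidin-1-oxyl) over 4 Å molecular sieves in 1,2-dichloroethane at 70 °C. This radical nitration–elimination avoids the β-nitro alcohol and any acylating agent.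

Third: step 7. The nitro group sits on a neopentyl-like carbon next to the quaternary centre and may react slowly, while a more basic Nef variant would invite retro-Michael cleavage. The fallback sets out from 18 and comes back at 19. A buffered reductive Nef reaction (aqueous TiCl3, NH4OAc, THF, rt) converts 18 into the aldehyde (3R)-4-({(11S)-11-[(2R)-2-(benzyloxycarbonyl)-5-oxo-2,5-dihydrofuran-2-yl]-12-oxododecyl}oxy)-3-hydroxy-4-oxobutanoic acid F3. F3 is oxidised at once under Pinnick conditions (NaClO2, NaH2PO4, 2-methylbut-2-ene, tBuOH/H2O, 0 °C) to 19, before the β-acyloxy aldehyde can epimerise or eliminate.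

Further compounds
F1 | step 5 | benzyl 5-[(triisopropylsilyl)oxy]furan-2-carboxylate | O=C(OCc1ccccc1)c1ccc(O[Si](C(C)C)(C(C)C)C(C)C)o1
F2 | step 2 | dodec-11-en-1-ol | OCCCCCCCCCCC=C
F3 | step 7 | (3R)-4-({(11S)-11-[(2R)-2-(benzyloxycarbonyl)-5-oxo-2,5-dihydrofuran-2-yl]-12-oxododecyl}oxy)-3-hydroxy-4-oxobutanoic acid | O=C(O)C[C@@H](O)C(=O)OCCCCCCCCCC[C@H](C=O)[C@@]1(C(=O)OCc2ccccc2)C=CC(=O)O1
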